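Count the impurity first.

starting material 0.30 M (fed, over 20 min); protic impurity 0.150 M; time 15 d; the fed solution adds 1.0 times the starting volume

    starting material ⇌ target (K1 = 0.10, k1 = 0.63 /h)
    isomer of the product A ⇌ starting material (k2 = 0.21 /h)
    starting material + protic impurity → quenched substrate (k3 = 4.6 /M/h)
    target ⇌ isomer of the product B (K4 = 0.40, k4 = 2.1 /h)
    target ⇌ isomer of the product A (K5 = 0.074, k5 = 1.1 /h)

- charges are per starting volume, the dose included; the dosed solution carries all of it
- the reaction counts as stopped when no species that holds the starting material changes by six tenths of a point or more over the second half of the time
- run time (flask): 15 d

- at 15 d, what has stopped the reaction, if anything has (all of the starting material has reacted / it is still moving / forward and back rates have come level)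
- share of the starting material used up at 15 d
- target at 15 d, in percent of the starting material charged
- isomer of the product B at 15 d, in percent of the starting material charged

In this flask, starting material, target and the isomers of the product A and B exchange reversibly as a single pool, while each protic impurity removes one starting material for good as quenched substrate. The fastest rung of the ladder is the exchange through target: the relaxation half-lives of its steps, each by its step alone, are 0.0434 h, 0.0943 h and 0.100 h, shorter than both the 20 min dose and the 1.0 h half-life of the quench at the charged impurity. The pool therefore stays near its equilibrium ratios while it is drained, and its sum of weights, starting material counted as one, is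

W = 1 + 0.10 + 0.10 · 0.40 + 0.10 · 0.074 = 1.147.

The next rung is the quench. The impurity is the limiting reagent, so the pool keeps what the impurity's charge leaves over, the surviving share φ, reckoned as one minus the equivalents of impurity and not below zero:

φ = (0.30 M − 0.150 M) / 0.30 M = 50.0%.

The last rung is the impurity's tail, in which the impurity falls pseudo-first-order with starting material held near its final level, reckoned for the diluted flask:

0.0654 M of starting material gives a half-life of 2.31 h.

This is far shorter than 15 d, so by hand this flask ends with forward and back rates level, conversion 56.4%, target 4.36% and isomer of the product B 1.74%.

The forecast gives forward and back rates have come level, 56.4%, 4.36% and 1.74%, holding that “That pool equilibrates quickly, in hours”. The simulation of this flask gives forward and back rates have come level, 56.4%, 4.36% and 1.74%.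

In this flask the relaxation half-life of 0.100 h is short against the 15 d run, and target reads 4.36% at 7.50 d and 4.36% at 15.0 d. At 15.0 d the pool species of this flask add up to 50.0% of the charge, against φ of 50.0%.

In the neighbour flask with 0.60 M of protic impurity, 2.00 equiv, φ is 0%, so the reckoning leaves no pool and 50.0% of the impurity over. That neighbour flask gives conversion 100%, target 0%, isomer of the product B 0% and 50% of its impurity left.

The numbers of this flask belong to no real substance; the run is a simulation.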